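**Plan**

- Briarane numbering throughout: ring A = C1, C10–C14 (drawn clockwise, β = toward the viewer = the face of the C15 methyl on C1); ring B = ten-membered C1–C10; ring C = lactone C7–O–C19–C17–C8.
- Retrosynthesis: first the O16–Si bond, then C2–C3 of ring B. The free allylic C2 carbinol lies between quaternary C1 and the Z C3=C4 alkene, so it is read as an alkenyl-metal addition to a non-enolisable aldehyde on C1. Then C8–C17 and O–C19 of ring C, then C8–C9, and in ring A the bonds C1–C14 and C10–C11.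
- Forward: ring A is made first by a catalytic asymmetric Diels–Alder reaction and is staged through a bridged C9/O12 lactone. The C8–C3 enyne ketone is joined by a boron aldol, ring C is closed by a samarium Reformatsky reaction, and ring B is closed last.
- Stereochemistry: C1/C10 come from the catalyst and the E dienophile, C11 from kinetic protonation, C12 from hydride delivery to the α face, and the 13,14-epoxide from C2–OH direction. C9 comes from Felkin–Anh addition, C7 from 1,3-syn reduction, C8/C17 from C7 during lactone closure, and C2 from C1 during the ring B closure.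

Key step: step 28

Assumption: the (R)-configured oxazaborolidinium ion is taken to expose the enal face that leads to the enantiomer drawn for 4; if the sense proves opposite, its (S)-antipode is used.

**Ring A (steps 1–12)**

Step 1
Reactants: 1 pent-1-en-3-one
Product: 2 (Z)-tert-butyldimethyl(penta-1,3-dien-3-yloxy)silane
Conditions: TBSOTf, Et3N, Et2O, 0 °C
Reagents that add atoms: tert-butyldimethylsilyl trifluoromethanesulfonate (CC(C)(C)[Si](C)(C)OS(=O)(=O)C(F)(F)F)
Why: Soft enolisation and O-silylation of the ethyl ketone (silyl enol ether formation) should give mainly the Z enol ether, whose methyl group then sits outside the s-cis diene.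

Step 2
Reactants: 2 silyloxydiene; 3 ethyl (E)-3-methyl-4-oxobut-2-enoate
Product: 4 ethyl 3-(tert-butyldimethylsilyloxy)-6-formyl-2,6-dimethylcyclohex-3-ene-1-carboxylate (ring A: 1β-CH3; 1α-CHO; 10β-CO2Et; 11α-CH3; C12=C13 enol ether)
Conditions: (R)-3,3-diphenyl-1-(2-methylphenyl)tetrahydro-1H,3H-pyrrolo[1,2-c][1,3,2]oxazaborole·HNTf2 (cat.), CH2Cl2, −78 to −40 °C
Reagents that add atoms: none
Why: In this enantioselective Lewis-acid-catalysed Diels–Alder reaction the activated formyl group directs the nucleophilic diene terminus C11 to C10 and C14 to C1, the E geometry of 3 fixes the trans relation of C2 and C9, the catalyst sets the absolute configuration at C1 and C10, and the endo formyl group is expected to place the C11 methyl on the α face, which step 5 corrects.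

Step 3
Reactants: 4 Diels–Alder adduct
Product: 5 C2 triethylsilyl ether of 4 (1α-CH2OSiEt3)
Conditions: [(Ph3P)CuH]6 (cat.), Et3SiH, toluene, rt
Reagents that add atoms: triethylsilane (CC[SiH](CC)CC)
Why: Copper-hydride-catalysed hydrosilylation of the aldehyde gives the silyl ether directly and leaves ester and silyl enol ether alone, so a free C2 hydroxyl never faces the C9 ester.

Step 4
Reactants: 5 silyl ether
Product: 6 11α-methyl enone (C12 ketone; C13=C14; 1α-CH2OSiEt3; 10β-CO2Et)
Conditions: Pd(OAc)2, MeCN, rt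
Reagents that add atoms: none
Why: Saegusa–Ito oxidation palladates the C12 silyl enol ether at C13 and eliminates hydride from C14, which places the alkene at C13=C14 without touching C10 or C11.

Step 5
Reactants: 6 11α-methyl enone
Product: 8 11β-methyl enone (C11 epimer of 6), via lithium dienolate 7 (not isolated)
Conditions: LDA, THF, −78 °C; then AcOH in THF, −78 °C
Reagents that add atoms: none
Why: Kinetic deprotonation at C11 (the only α′ hydrogen) and kinetic protonation of the cross-conjugated enolate from the α face, anti to the C10 ester, should give the cis C10/C11 ketone, as in the protonation of 2-methyl-3-substituted cyclohexanone enolates.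

Step 6
Reactants: 8 11β-methyl enone
Product: 10 bridged lactone (C9 carbonyl on the 12β oxygen; C13=C14; 1α-CH2OSiEt3), via 12β-allylic alcohol 9 (not isolated)
Conditions: NaBH4, CeCl3·7H2O, MeOH, −78 °C; then DBU (cat.), toluene, 60 °C
Reagents that add atoms: none
Why: Luche 1,2-reduction should deliver hydride to the α face because the β face is screened by the C11 methyl or the axial C10 ester in either half-chair, and only the resulting 12β-alcohol can lactonise onto the cis C10 ester, so the base-catalysed ring closure also removes any 12α epimer.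

Step 7
Reactants: 10 bridged lactone
Product: 11 hydroxy lactone (1α-CH2OH)
Conditions: HF·pyridine, pyridine, THF, 0 °C
Reagents that add atoms: none
Why: Fluoride cleavage of the primary triethylsilyl ether (desilylation) frees the C2 hydroxyl, which cannot migrate onto C9 because it stands trans-diaxial to the lactone arm.

Step 8
Reactants: 11 hydroxy lactone
Product: 12 13α,14α-epoxy hydroxy lactone
Conditions: VO(acac)2 (cat.), t-BuOOH, CH2Cl2, 0 °C to rt
Reagents that add atoms: tert-butyl hydroperoxide (CC(C)(C)OO)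
Why: In this hydroxyl-directed epoxidation the pseudo-axial homoallylic C2–OH on the α face delivers oxygen to the α face of C13=C14, while the lactone masks the C12 oxygen and screens the β face.

Step 9
Reactants: 12 epoxy hydroxy lactone
Product: 13 triethylsilyl ether of 12
Conditions: TESCl, imidazole, CH2Cl2, 0 °C
Reagents that add atoms: chlorotriethylsilane (CC[Si](Cl)(CC)CC)
Why: Silylation of the primary neopentyl alcohol gives the C2 protecting group that is later removed in the presence of the C16 tert-butyldimethylsilyl ether.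

Step 10
Reactants: 13 silylated epoxy lactone
Product: 14 12β-hydroxy N-methoxy-N-methylamide (C9 amide on C10β)
Conditions: MeNH(OMe)·HCl, i-PrMgCl, THF, −20 °C
Reagents that add atoms: N,O-dimethylhydroxylamine hydrochloride (CNOC.Cl)
Why: Aminolysis of the strained bridged lactone by the chloromagnesium amide gives the N-methoxy-N-methylamide and frees the 12β-hydroxyl, and the low temperature keeps the magnesium alkoxide from attacking the neighbouring epoxide.

Step 11
Reactants: 14 hydroxy amide
Product: 15 12β-acetate of 14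
Conditions: Ac2O, DMAP (cat.), pyridine, CH2Cl2, rt
Reagents that add atoms: acetic anhydride (CC(=O)OC(C)=O)
Why: DMAP-catalysed acetylation installs the C12 acetate of the target on the only free hydroxyl.

Step 12
Reactants: 15 acetoxy amide
Product: 16 ring A aldehyde (12β-acetoxy-13α,14α-epoxy-1β,11β-dimethyl-1α-(triethylsilyloxymethyl)cyclohexane-10β-carbaldehyde; briarane locants)
Conditions: Cp2Zr(H)Cl, THF, rt
Reagents that add atoms: none
Why: Reduction of the N-methoxy-N-methylamide to the aldehyde with Cp2Zr(H)Cl (amide-to-aldehyde reduction) is known to spare acetates and silyl ethers, and the neutral conditions should leave C10 unepimerised.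

**C8–C3 fragment (steps 13–16)**

Step 13
Reactants: 17 (4-methoxyphenyl)methanol; 18 2-chloro-N-methoxy-N-methylacetamide
Product: 20 N-methoxy-2-[(4-methoxybenzyl)oxy]-N-methylacetamide, via sodium 4-methoxybenzyl oxide 19 (not isolated)
Conditions: NaH, THF, 0 °C to rt
Reagents that add atoms: none
Why: Williamson ether synthesis on the activated α-chloro amide gives the C8 carbon with its oxygen already protected.

Step 14
Reactants: 21 tert-butyldimethyl(prop-2-yn-1-yloxy)silane; 20 N-methoxy-N-methylamide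
Product: 23 5-(tert-butyldimethylsilyloxy)-1-[(4-methoxybenzyl)oxy]pent-3-yn-2-one, via lithium acetylide 22 (not isolated)
Conditions: n-BuLi, THF, −78 °C; then 20, −78 to 0 °C; H2O
Reagents that add atoms: none
Why: Acylation of the lithium acetylide by the N-methoxy-N-methylamide stops at the ketone stage and gives the ynone (ketone synthesis from an N-methoxy-N-methylamide).

Step 15
Reactants: 23 ynone
Product: 24 (Z)-5-(tert-butyldimethylsilyloxy)-4-iodo-1-[(4-methoxybenzyl)oxy]pent-3-en-2-one
Conditions: NaI, AcOH, MeCN, rt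
Reagents that add atoms: sodium iodide ([Na+].[I-])
Why: Conjugate addition of iodide to the ynone followed by anti protonation (hydroiodination of an activated alkyne) gives the Z β-iodo enone, in which the acyl carbon C7 is cis to iodine and trans to C16.

Step 16
Reactants: 24 iodo enone; 25 ethynyltrimethylsilane
Product: 26 (E)-4-[(tert-butyldimethylsilyloxy)methyl]-1-[(4-methoxybenzyl)oxy]-6-(trimethylsilyl)hex-3-en-5-yn-2-one (C8 to C3 with C16)
Conditions: PdCl2(PPh3)2 (cat.), CuI (cat.), Et3N, THF, rt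
Reagents that add atoms: none
Why: Sonogashira coupling replaces iodine with retention, so C7 and C4 end up cis on C5=C6 as ring B requires.

**Coupling, ring C and ring B (steps 17–29)**

Step 17
Reactants: 26 enyne ketone; 16 ring A aldehyde
Product: 28 aldol adduct (9R-hydroxy; 8-OPMB anti to 9-OH; C7 ketone), via boron enolate 27 (not isolated)
Conditions: (c-C6H11)2BCl, Et3N, Et2O, −78 to 0 °C; then 16, −78 to −20 °C; MeOH, pH 7 buffer
Reagents that add atoms: none
Why: In this boron aldol reaction the E enol borinate of the α-alkoxy ketone reacts through a Zimmerman–Traxler chair to give the 8,9-anti adduct, and Felkin–Anh addition anti to the quaternary C1 branch of the aldehyde should set C9 as R.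

Step 18
Reactants: 28 aldol adduct
Product: 29 (7S,9R)-diol (7-OH syn to 9-OH)
Conditions: Et2BOMe, NaBH4, THF/MeOH 4:1, −78 °C; then AcOH, MeOH
Reagents that add atoms: none
Why: Narasaka–Prasad reduction delivers external hydride to the boron chelate of the β-hydroxy enone and gives the 1,3-syn diol, which sets C7 from C9 whatever the configuration at C8.

Step 19
Reactants: 29 diol; 30 2-bromopropanoyl bromide (racemic)
Product: 31 C7 2-bromopropanoate (9-OH free; both epimers at the CHBr carbon)
Conditions: pyridine, CH2Cl2, −78 to −40 °C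
Reagents that add atoms: none
Why: Site-selective O-acylation should occur at the less hindered allylic C7 hydroxyl, because the C9 hydroxyl is flanked by the ring A carbon C10 next to quaternary C1.

Step 20
Reactants: 31 bromopropanoate
Product: 32 9-acetate of 31
Conditions: Ac2O, DMAP (cat.), pyridine, CH2Cl2, 0 °C to rt
Reagents that add atoms: acetic anhydride (CC(=O)OC(C)=O)
Why: DMAP-catalysed acetylation of the remaining hindered secondary hydroxyl installs the C9 acetate of the target.

Step 21
Reactants: 32 acetate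
Product: 33 C8 alcohol
Conditions: DDQ, CH2Cl2/pH 7 buffer, 0 °C
Reagents that add atoms: none
Why: Oxidative cleavage of the 4-methoxybenzyl ether by DDQ leaves silyl ethers, esters, the epoxide and the enyne untouched.

Step 22
Reactants: 33 C8 alcohol
Product: 34 C8 ketone (9-OAc; 7-O-bromopropanoyl)
Conditions: DMP, NaHCO3, CH2Cl2, 0 °C
Reagents that add atoms: none
Why: Buffered Dess–Martin oxidation gives the base-sensitive α,α′-diacyloxy ketone under neutral conditions, so C7 and C9 should not epimerise.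

Step 23
Reactants: 34 keto bromo ester
Product: 36 ring C lactone (7S; 8S; 17R; 8-OH free; silylated enyne), via samarium enolate 35 (not isolated)
Conditions: SmI2 (2.2 equiv), THF, −78 °C; aq. NH4Cl
Reagents that add atoms: none
Why: In this intramolecular Reformatsky reaction the trivalent samarium enolate formed from the C–Br bond adds to the chelated C8 ketone to close the five-membered lactone, with the bulky C9 branch trans to the C6 substituent (8-OH cis to C6) and the C17 methyl trans to the C9 branch, the latter also being the thermodynamic arrangement at the epimerisable C17.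

Step 24
Reactants: 36 lactone
Product: 37 iodoalkyne (C3–I)
Conditions: NIS, AgNO3 (cat.), DMF, rt, dark
Reagents that add atoms: N-iodosuccinimide (O=C1CCC(=O)N1I)
Why: Silver-catalysed iododesilylation converts the alkynylsilane directly into the 1-iodoalkyne under neutral conditions that the acetates do not feel.

Step 25
Reactants: 37 iodoalkyne
Product: 38 (3Z)-alkenyl iodide (C2 silyl ether)
Conditions: 2-nitrobenzenesulfonohydrazide, Et3N, THF/i-PrOH, rt
Reagents that add atoms: none
Why: Diimide reduction adds hydrogen syn to the iodoalkyne and gives the Z alkenyl iodide, while the trisubstituted C5=C6 alkene reacts much more slowly.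

Step 26
Reactants: 38 alkenyl iodide
Product: 39 C2 alcohol
Conditions: PPTS, MeOH/CH2Cl2, 0 °C
Reagents that add atoms: none
Why: Acid-catalysed methanolysis removes the triethylsilyl ether much faster than the C16 tert-butyldimethylsilyl ether (selective desilylation).

Step 27
Reactants: 39 C2 alcohol
Product: 40 seco aldehyde (C2 aldehyde on C1; Z-C3 iodide; 16-OTBS)
Conditions: DMP, NaHCO3, CH2Cl2, 0 °C to rt
Reagents that add atoms: none
Why: Dess–Martin oxidation of the only primary alcohol gives the neopentyl, non-enolisable aldehyde and does not touch the tertiary C8 hydroxyl.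

Step 28
Reactants: 40 seco aldehyde
Product: 42 16-O-tert-butyldimethylsilyl derivative of the target, via alkenylchromium species 41 (not isolated)
Conditions: CrCl2 (excess), NiCl2 (cat.), degassed DMSO/THF, rt, slow addition to about 1 mM
Reagents that add atoms: none
Why: Zerovalent nickel, formed from NiCl2 by CrCl2, inserts into the C3–I bond with retention of the Z geometry, the alkenyl group passes to trivalent chromium (41), and this adds to the C2 aldehyde, which is the only aldehyde present; the closest known reaction type is the Nozaki–Hiyama–Kishi macrocyclisation of alkenyl iodide aldehydes to medium-ring allylic alcohols. Ring B closes by a 10-exo-trig nucleophilic 1,2-addition that forms C2–C3. The new C2 centre is controlled by quaternary C1: the C=O is expected to lie anti to the C1–C14 (epoxide) bond, and the chain anchored at C10 reaches the carbonyl face remote from the C15 methyl, which gives the 2S alkoxide. The step needs chemoselectivity (acetates, lactone, epoxide, silyl ether and free C8–OH are inert to the organochromium), retention of alkene geometry, and cyclisation over oligomerisation; the trans C2 and C9 arms on ring A, the rigid lactone and the two ring-cis alkenes hold C2 and C3 close, and high dilution supports this.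

Step 29
Reactants: 42 silyl ether
Product: 43 target
Conditions: HF·pyridine, pyridine, THF, 0 °C to rt
Reagents that add atoms: none
Why: Buffered fluoride desilylation frees the primary allylic C16 alcohol without acetate migration or epoxide opening.

**Compound list**

1 | pent-1-en-3-one | CCC(=O)C=C | starting material
2 | (Z)-tert-butyldimethyl(penta-1,3-dien-3-yloxy)silane | C=C/C(O[Si](C)(C)C(C)(C)C)=C/C | intermediate
3 | ethyl (E)-3-methyl-4-oxobut-2-enoate | CCOC(=O)/C=C(\C)C=O | starting material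
4 | ethyl 3-(tert-butyldimethylsilyloxy)-6-formyl-2,6-dimethylcyclohex-3-ene-1-carboxylate (1β-CH3, 1α-CHO, 10β-CO2Et, 11α-CH3) | CC(C)(C)[Si](C)(C)OC=1[C@@H](C)[C@H](C(=O)OCC)[C@@](C)(C=O)CC=1 | intermediate
5 | C2 triethylsilyl ether of 4 | CC(C)(C)[Si](C)(C)OC=1[C@@H](C)[C@H](C(=O)OCC)[C@@](C)(CO[Si](CC)(CC)CC)CC=1 | intermediate
6 | 11α-methyl enone (C12 ketone, C13=C14) | O=C1[C@@H](C)[C@H](C(=O)OCC)[C@@](C)(CO[Si](CC)(CC)CC)C=C1 | intermediate
7 | lithium dienolate of 6 (C11=C12–OLi) | [Li+].[O-]C1=C(C)[C@H](C(=O)OCC)[C@@](C)(CO[Si](CC)(CC)CC)C=C1 | intermediate (not isolated)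
8 | 11β-methyl enone | O=C1[C@H](C)[C@H](C(=O)OCC)[C@@](C)(CO[Si](CC)(CC)CC)C=C1 | intermediate
9 | 12β-allylic alcohol | O[C@@H]1[C@H](C)[C@H](C(=O)OCC)[C@@](C)(CO[Si](CC)(CC)CC)C=C1 | intermediate (not isolated)
10 | bridged lactone (C9 carbonyl on 12β-O), C2 silyl ether | O=C2O[C@@H]1[C@H](C)[C@H]2[C@@](C)(CO[Si](CC)(CC)CC)C=C1 | intermediate
11 | hydroxy lactone (1α-CH2OH) | O=C2O[C@@H]1[C@H](C)[C@H]2[C@@](C)(CO)C=C1 | intermediate
12 | 13α,14α-epoxy hydroxy lactone | O=C2O[C@@H]1[C@H](C)[C@H]2[C@@](C)(CO)[C@H]3O[C@@H]13 | intermediate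
13 | triethylsilyl ether of 12 | O=C2O[C@@H]1[C@H](C)[C@H]2[C@@](C)(CO[Si](CC)(CC)CC)[C@H]3O[C@@H]13 | intermediate
14 | 12β-hydroxy N-methoxy-N-methylamide | O[C@@H]1[C@H](C)[C@H](C(=O)N(C)OC)[C@@](C)(CO[Si](CC)(CC)CC)[C@H]2O[C@@H]12 | intermediate
15 | 12β-acetoxy N-methoxy-N-methylamide | CC(=O)O[C@@H]1[C@H](C)[C@H](C(=O)N(C)OC)[C@@](C)(CO[Si](CC)(CC)CC)[C@H]2O[C@@H]12 | intermediate
16 | ring A aldehyde (12β-OAc, 13α,14α-epoxide, 11β-CH3, 10β-CHO, 1β-CH3, 1α-CH2OSiEt3) | CC(=O)O[C@@H]1[C@H](C)[C@H](C=O)[C@@](C)(CO[Si](CC)(CC)CC)[C@H]2O[C@@H]12 | intermediate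
17 | (4-methoxyphenyl)methanol | COc1ccc(CO)cc1 | starting material
18 | 2-chloro-N-methoxy-N-methylacetamide | CON(C)C(=O)CCl | starting material
19 | sodium 4-methoxybenzyl oxide | [Na+].COc1ccc(C[O-])cc1 | intermediate (not isolated)
20 | N-methoxy-2-[(4-methoxybenzyl)oxy]-N-methylacetamide | COc1ccc(COCC(=O)N(C)OC)cc1 | intermediate
21 | tert-butyldimethyl(prop-2-yn-1-yloxy)silane | C#CCO[Si](C)(C)C(C)(C)C | starting material
22 | lithium acetylide of 21 | [Li]C#CCO[Si](C)(C)C(C)(C)C | intermediate (not isolated)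
23 | 5-(tert-butyldimethylsilyloxy)-1-[(4-methoxybenzyl)oxy]pent-3-yn-2-one | COc1ccc(COCC(=O)C#CCO[Si](C)(C)C(C)(C)C)cc1 | intermediate
24 | (Z)-5-(tert-butyldimethylsilyloxy)-4-iodo-1-[(4-methoxybenzyl)oxy]pent-3-en-2-one | COc1ccc(COCC(=O)/C=C(\I)CO[Si](C)(C)C(C)(C)C)cc1 | intermediate
25 | ethynyltrimethylsilane | C#C[Si](C)(C)C | starting material
26 | (E)-4-[(tert-butyldimethylsilyloxy)methyl]-1-[(4-methoxybenzyl)oxy]-6-(trimethylsilyl)hex-3-en-5-yn-2-one | COc1ccc(COCC(=O)/C=C(\C#C[Si](C)(C)C)CO[Si](C)(C)C(C)(C)C)cc1 | intermediate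
27 | (E)-dicyclohexylboron enolate of 26 | COc1ccc(CO/C=C(/OB(C2CCCCC2)C2CCCCC2)\C=C(/C#C[Si](C)(C)C)CO[Si](C)(C)C(C)(C)C)cc1 | intermediate (not isolated)
28 | aldol adduct (9R-OH, 8-OPMB anti, C7 ketone) | CC(=O)O[C@@H]1[C@H](C)[C@H]([C@@H](O)[C@@H](OCc3ccc(OC)cc3)C(=O)/C=C(CO[Si](C)(C)C(C)(C)C)\C#C[Si](C)(C)C)[C@@](C)(CO[Si](CC)(CC)CC)[C@H]2O[C@@H]12 | intermediate
29 | (7S,9R)-syn-diol | CC(=O)O[C@@H]1[C@H](C)[C@H]([C@@H](O)[C@@H](OCc3ccc(OC)cc3)[C@H](/C=C(CO[Si](C)(C)C(C)(C)C)\C#C[Si](C)(C)C)O)[C@@](C)(CO[Si](CC)(CC)CC)[C@H]2O[C@@H]12 | intermediate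
30 | 2-bromopropanoyl bromide (racemic) | CC(Br)C(Br)=O | starting material
31 | C7 2-bromopropanoate (9-OH free) | CC(=O)O[C@@H]1[C@H](C)[C@H]([C@@H](O)[C@@H](OCc3ccc(OC)cc3)[C@H](/C=C(CO[Si](C)(C)C(C)(C)C)\C#C[Si](C)(C)C)OC(=O)C(C)Br)[C@@](C)(CO[Si](CC)(CC)CC)[C@H]2O[C@@H]12 | intermediate
32 | 9-acetate of 31 | CC(=O)O[C@@H]1[C@H](C)[C@H]([C@@H](OC(C)=O)[C@@H](OCc3ccc(OC)cc3)[C@H](/C=C(CO[Si](C)(C)C(C)(C)C)\C#C[Si](C)(C)C)OC(=O)C(C)Br)[C@@](C)(CO[Si](CC)(CC)CC)[C@H]2O[C@@H]12 | intermediate
33 | C8 alcohol | CC(=O)O[C@@H]1[C@H](C)[C@H]([C@@H](OC(C)=O)[C@@H](O)[C@H](/C=C(CO[Si](C)(C)C(C)(C)C)\C#C[Si](C)(C)C)OC(=O)C(C)Br)[C@@](C)(CO[Si](CC)(CC)CC)[C@H]2O[C@@H]12 | intermediate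
34 | C8 ketone | CC(=O)O[C@@H]1[C@H](C)[C@H]([C@@H](OC(C)=O)C(=O)[C@H](/C=C(CO[Si](C)(C)C(C)(C)C)\C#C[Si](C)(C)C)OC(=O)C(C)Br)[C@@](C)(CO[Si](CC)(CC)CC)[C@H]2O[C@@H]12 | intermediate
35 | samarium enolate of 34 (trivalent samarium) | CC(=O)O[C@@H]1[C@H](C)[C@H]([C@@H](OC(C)=O)C(=O)[C@H](/C=C(CO[Si](C)(C)C(C)(C)C)\C#C[Si](C)(C)C)OC(=CC)O[Sm](I)I)[C@@](C)(CO[Si](CC)(CC)CC)[C@H]2O[C@@H]12 | intermediate (not isolated)
36 | ring C lactone (7S,8S,17R), silylated enyne | CC(=O)O[C@@H]1[C@H](C)[C@H]([C@@H](OC(C)=O)[C@@]3(O)[C@H](/C=C(CO[Si](C)(C)C(C)(C)C)\C#C[Si](C)(C)C)OC(=O)[C@@H]3C)[C@@](C)(CO[Si](CC)(CC)CC)[C@H]2O[C@@H]12 | intermediate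
37 | iodoalkyne | CC(=O)O[C@@H]1[C@H](C)[C@H]([C@@H](OC(C)=O)[C@@]3(O)[C@H](/C=C(CO[Si](C)(C)C(C)(C)C)\C#CI)OC(=O)[C@@H]3C)[C@@](C)(CO[Si](CC)(CC)CC)[C@H]2O[C@@H]12 | intermediate
38 | (3Z)-alkenyl iodide, C2 triethylsilyl ether | CC(=O)O[C@@H]1[C@H](C)[C@H]([C@@H](OC(C)=O)[C@@]3(O)[C@H](/C=C(CO[Si](C)(C)C(C)(C)C)\C=C/I)OC(=O)[C@@H]3C)[C@@](C)(CO[Si](CC)(CC)CC)[C@H]2O[C@@H]12 | intermediate
39 | C2 alcohol | CC(=O)O[C@@H]1[C@H](C)[C@H]([C@@H](OC(C)=O)[C@@]3(O)[C@H](/C=C(CO[Si](C)(C)C(C)(C)C)\C=C/I)OC(=O)[C@@H]3C)[C@@](C)(CO)[C@H]2O[C@@H]12 | intermediate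
40 | seco aldehyde | CC(=O)O[C@@H]1[C@H](C)[C@H]([C@@H](OC(C)=O)[C@@]3(O)[C@H](/C=C(CO[Si](C)(C)C(C)(C)C)\C=C/I)OC(=O)[C@@H]3C)[C@@](C)(C=O)[C@H]2O[C@@H]12 | intermediate
41 | alkenylchromium dichloride of 40 (trivalent chromium) | CC(=O)O[C@@H]1[C@H](C)[C@H]([C@@H](OC(C)=O)[C@@]3(O)[C@H](/C=C(CO[Si](C)(C)C(C)(C)C)\C=C/[Cr](Cl)Cl)OC(=O)[C@@H]3C)[C@@](C)(C=O)[C@H]2O[C@@H]12 | intermediate (not isolated)
42 | 16-O-tert-butyldimethylsilyl derivative of the target | CC(=O)O[C@@H]1[C@H](C)[C@@H]2[C@@H](OC(C)=O)[C@@]3(O)[C@H](/C=C(CO[Si](C)(C)C(C)(C)C)\C=C/[C@H](O)[C@@]2(C)[C@H]2O[C@@H]12)OC(=O)[C@@H]3C | intermediate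
43 | target | CC(=O)O[C@@H]1[C@H](C)[C@@H]2[C@@H](OC(C)=O)[C@@]3(O)[C@H](/C=C(CO)\C=C/[C@H](O)[C@@]2(C)[C@H]2O[C@@H]12)OC(=O)[C@@H]3C | target

**Step count and risks**

Total step count: 29.
Longest linear sequence: 25 steps (steps 1–12, then 17–29); steps 13–16 make the C8–C3 fragment.

Steps most likely to fail:

1. Step 28 (ring B closure). The risk is attack on the wrong face of the C2 aldehyde, or poor facial discrimination, so that the 2-epimer predominates. The fallback sets C2 by reduction instead of during C–C bond formation. It sets out from 40 and runs the cyclisation unchanged. The epimeric carbinol F1 is oxidised with DMP to the ring B C2 ketone F2. A 1,2-reduction from the open peripheral face (NaBH4, CeCl3, MeOH, −78 °C, or a borane with a chiral oxazaborolidine if reagent control is needed) then returns to 42.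

2. Step 23 (ring C closure). The risk is single-electron reduction of the ketone with loss of the C7 or C9 acyloxy group, competing with enolate formation. The fallback generates the enolate by hydrometalation instead of electron transfer. It sets out from 32, where DBU in CH2Cl2 eliminates HBr from the bromopropanoate to give acrylate F3. DDQ then gives alcohol F4 and DMP gives keto acrylate F5. A copper-hydride-catalysed intramolecular reductive aldol reaction (Cu(OAc)2, 1,1′-bis(diphenylphosphino)ferrocene, 1,1,3,3-tetramethyldisiloxane, THF, rt, then aqueous work-up) closes the lactone with the methyl cis to the hydroxyl and returns to 36.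

3. Step 5 (C11). The risk is protonation from the β face, or equilibration, which would leave the 11α-methyl epimer. The fallback transfers a hydrogen atom to a planar C11 radical instead of protonating an enolate. It sets out from 6: LDA followed by N-bromosuccinimide gives the C11 bromide F6 (either epimer). (Me3Si)3SiH with Et3B/air in toluene at −78 °C then delivers hydrogen from the bulky silane to the α face and returns to 8.

**Further compounds**

F1 | step 28 | 2-epi-16-O-tert-butyldimethylsilyl derivative of the target (2R carbinol) | CC(=O)O[C@@H]1[C@H](C)[C@@H]2[C@@H](OC(C)=O)[C@@]3(O)[C@H](/C=C(CO[Si](C)(C)C(C)(C)C)\C=C/[C@@H](O)[C@@]2(C)[C@H]2O[C@@H]12)OC(=O)[C@@H]3C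
F2 | step 28 | ring B C2 ketone (2-dehydro-42) | CC(=O)O[C@@H]1[C@H](C)[C@@H]2[C@@H](OC(C)=O)[C@@]3(O)[C@H](/C=C(CO[Si](C)(C)C(C)(C)C)\C=C/C(=O)[C@@]2(C)[C@H]2O[C@@H]12)OC(=O)[C@@H]3C
F3 | step 23 | C7 acrylate (9-OAc, 8-OPMB) | CC(=O)O[C@@H]1[C@H](C)[C@H]([C@@H](OC(C)=O)[C@@H](OCc3ccc(OC)cc3)[C@H](/C=C(CO[Si](C)(C)C(C)(C)C)\C#C[Si](C)(C)C)OC(=O)C=C)[C@@](C)(CO[Si](CC)(CC)CC)[C@H]2O[C@@H]12
F4 | step 23 | C7 acrylate C8 alcohol | CC(=O)O[C@@H]1[C@H](C)[C@H]([C@@H](OC(C)=O)[C@@H](O)[C@H](/C=C(CO[Si](C)(C)C(C)(C)C)\C#C[Si](C)(C)C)OC(=O)C=C)[C@@](C)(CO[Si](CC)(CC)CC)[C@H]2O[C@@H]12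
F5 | step 23 | C7 acrylate C8 ketone | CC(=O)O[C@@H]1[C@H](C)[C@H]([C@@H](OC(C)=O)C(=O)[C@H](/C=C(CO[Si](C)(C)C(C)(C)C)\C#C[Si](C)(C)C)OC(=O)C=C)[C@@](C)(CO[Si](CC)(CC)CC)[C@H]2O[C@@H]12
F6 | step 5 | C11 bromide of enone 6 (either epimer at C11) | O=C1C(C)(Br)[C@H](C(=O)OCC)[C@@](C)(CO[Si](CC)(CC)CC)C=C1
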